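## Retrosynthetic overview

1. Final operations: global desilylation, then back through the ester C–O bond (Steglich) between a 4‑silyloxybenzoic acid and the secondary OH of a 1‑O‑trienyl‑3‑O‑silyl‑sn‑glycerol. The stereocentre comes from (R)‑solketal.
2. The central C6=C7 alkene of the triene is opened to an anti β‑hydroxysilane (Peterson olefination, anti mode).
3. Key C6–C7 bond: carbonyl allylation of a C1–C6 (E)‑enal, which already carries the glycerol acetonide, with the α‑silylallyl titanate from (E)‑hex‑2‑enyl(trimethyl)silane (C7–C12).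
4. The enal comes from solketal pent‑4‑enyl ether and crotonaldehyde (cross‑metathesis). The allylsilane comes from pent‑1‑yne via the (E)‑vinyl iodide and Me3SiCH2MgCl.
5. No ring is constructed: the benzene ring and the temporary dioxolane ring arrive with purchased materials.

Assumptions: (i) 14 forms as the anti pair (6R,7S)/(6S,7R) relative to the fixed dioxolane centre; one member is drawn and both converge in step 6. (ii) Species made by one reagent and consumed by a reagent added later in the same flask are numbered as intermediates; fleeting mechanistic species are not. (iii) Cyclopentadienyl ligands are drawn σ‑bound in SMILES.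

## Route

Step 1
Reactants: 1 (R)‑solketal, [(4R)‑2,2‑dimethyl‑1,3‑dioxolan‑4‑yl]methanol; 2 5‑bromopent‑1‑ene
Product: 4 (4R)‑2,2‑dimethyl‑4‑[(pent‑4‑en‑1‑yloxy)methyl]‑1,3‑dioxolane, via sodium [(4R)‑2,2‑dimethyl‑1,3‑dioxolan‑4‑yl]methanolate 3 (not isolated)
Conditions: NaH, THF/DMF, 0 °C; then 2, Bu4NI (cat.), rt
Reagents that add atoms: sodium hydride [Na+].[H-] (Na of 3 only)
Why: Williamson ether synthesis on a primary bromide; the stereocentre is not a reacting atom and keeps its configuration.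

Step 2
Reactants: 4; 5 (E)‑but‑2‑enal (crotonaldehyde, 5 equiv)
Product: 6 (2E)‑6‑{[(4R)‑2,2‑dimethyl‑1,3‑dioxolan‑4‑yl]methoxy}hex‑2‑enal
Conditions: second‑generation Hoveyda–Grubbs catalyst RuCl2(H2IMes)(=CH‑C6H4‑2‑OiPr) (3 mol %), CH2Cl2, 40 °C
Reagents that add atoms: none
Why: Olefin cross‑metathesis of a terminal alkene with an electron‑poor enal partner gives the conjugated E‑enal under thermodynamic control, and the acetonide is inert to the ruthenium carbene.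

Step 3
Reactants: 7 pent‑1‑yne
Product: 9 (1E)‑1‑iodopent‑1‑ene, via chlorobis(cyclopentadienyl)[(1E)‑pent‑1‑en‑1‑yl]zirconium 8 (not isolated)
Conditions: Cp2Zr(H)Cl, CH2Cl2, rt; then I2, 0 °C
Reagents that add atoms: Schwartz reagent Cp2Zr(H)Cl [H][Zr](Cl)(C1C=CC=C1)C1C=CC=C1 (in 8 only); iodine II
Why: Hydrozirconation adds Zr–H syn and anti‑Markovnikov, and iododezirconation proceeds with retention, so only the E‑vinyl iodide forms.

Step 4
Reactants: 9; 10 (trimethylsilyl)methylmagnesium chloride Me3SiCH2MgCl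
Product: 11 [(2E)‑hex‑2‑en‑1‑yl](trimethyl)silane
Conditions: Pd(PPh3)4 (3 mol %), THF, 0 °C → rt
Reagents that add atoms: none
Why: Kumada–Corriu cross‑coupling of a vinyl iodide with a Grignard reagent lacking β‑hydrogens proceeds with retention of the E geometry and gives the allylsilane as a single regioisomer.

Step 5
Reactants: 11 (1.5 equiv); 6
Product: 14 (4E,6R*,7S*,8E)‑1‑{[(4R)‑2,2‑dimethyl‑1,3‑dioxolan‑4‑yl]methoxy}‑7‑(trimethylsilyl)dodeca‑4,8‑dien‑6‑ol, via [(2E)‑1‑(trimethylsilyl)hex‑2‑en‑1‑yl]lithium 12 (not isolated), via lithium tetraisopropoxy[(1E)‑1‑(trimethylsilyl)hex‑1‑en‑3‑yl]titanate 13 (not isolated)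
Conditions: 11, s‑BuLi, TMEDA, THF, −78 → −30 °C; Ti(OiPr)4, −78 °C; then 6, −78 → −20 °C; then H2O
Reagents that add atoms: sec‑butyllithium CCC(C)[Li] (Li of 12 and 13 only); titanium tetraisopropoxide CC(C)O[Ti](OC(C)C)(OC(C)C)OC(C)C (in 13 only)
Why: Carbonyl allylation in which the α‑silylallyl titanate adds 1,2 to the enal at the silicon‑bearing carbon through a closed chair (Zimmerman–Traxler‑type) transition state with the E‑vinylsilane and the propyl group equatorial, giving the anti (6R*,7S*) β‑hydroxysilane and an 8E alkene; both new centres are erased in step 6, so only their relative configuration matters.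

Step 6
Reactants: 14
Product: 15 (4R)‑4‑({[(4E,6E,8E)‑dodeca‑4,6,8‑trien‑1‑yl]oxy}methyl)‑2,2‑dimethyl‑1,3‑dioxolane
Conditions: MsCl, Et3N, CH2Cl2, −20 → 0 °C
Reagents that add atoms: none
Why: Peterson olefination in its anti mode, in which the β‑silyl mesylate loses Me3Si and OMs antiperiplanar, so the anti adduct gives the 6E alkene without acid that would endanger the acetonide.

Step 7
Reactants: 15
Product: 16 (2S)‑3‑{[(4E,6E,8E)‑dodeca‑4,6,8‑trien‑1‑yl]oxy}propane‑1,2‑diol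
Conditions: AcOH/H2O (4:1), 40 °C, argon, dark
Reagents that add atoms: none
Why: Acid‑catalysed acetal hydrolysis cleaves only the ketal C–O bonds, so the C2 configuration is kept, and the unfunctionalised triene tolerates dilute acetic acid.

Step 8
Reactants: 16
Product: 17 (2R)‑1‑{[tert‑butyl(dimethyl)silyl]oxy}‑3‑{[(4E,6E,8E)‑dodeca‑4,6,8‑trien‑1‑yl]oxy}propan‑2‑ol
Conditions: TBSCl (1.05 equiv), imidazole, CH2Cl2, −20 → 0 °C
Reagents that add atoms: tert‑butyldimethylsilyl chloride CC(C)(C)[Si](C)(C)Cl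
Why: Regioselective silylation, since the bulky silyl chloride reacts with the primary hydroxyl much faster than with the secondary one (the descriptor changes from S to R only because of CIP priorities).

Step 9
Reactants: 18 4‑hydroxybenzoic acid
Product: 20 4‑{[tert‑butyl(dimethyl)silyl]oxy}benzoic acid, via tert‑butyl(dimethyl)silyl 4‑{[tert‑butyl(dimethyl)silyl]oxy}benzoate 19 (not isolated)
Conditions: TBSCl (2.3 equiv), imidazole, DMF, rt; then AcOH/THF/H2O (3:1:1), rt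
Reagents that add atoms: tert‑butyldimethylsilyl chloride CC(C)(C)[Si](C)(C)Cl
Why: Exhaustive silylation followed by selective hydrolysis of the far more labile silyl ester leaves the aryl silyl ether in place.

Step 10
Reactants: 17; 20 (1.3 equiv)
Product: 21 (2R)‑1‑{[tert‑butyl(dimethyl)silyl]oxy}‑3‑{[(4E,6E,8E)‑dodeca‑4,6,8‑trien‑1‑yl]oxy}propan‑2‑yl 4‑{[tert‑butyl(dimethyl)silyl]oxy}benzoate
Conditions: DCC, DMAP (0.3 equiv), CH2Cl2, 0 °C → rt
Reagents that add atoms: none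
Why: Steglich esterification acylates the secondary alcohol through an acylpyridinium intermediate without touching the C–O bond at the stereocentre, so configuration is retained.

Step 11
Reactants: 21
Product: 22 (2S)‑1‑{[(4E,6E,8E)‑dodeca‑4,6,8‑trien‑1‑yl]oxy}‑3‑hydroxypropan‑2‑yl 4‑hydroxybenzoate (CNP0352133.1)
Conditions: HF·pyridine, pyridine, THF, 0 °C → rt; Me3SiOMe quench
Reagents that add atoms: none
Why: Fluoride‑mediated desilylation under pyridine‑buffered, near‑neutral conditions removes the aryl and primary silyl ethers while suppressing 2→3 acyl migration.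

## Compound list

1 | (R)‑solketal, [(4R)‑2,2‑dimethyl‑1,3‑dioxolan‑4‑yl]methanol | CC1(C)OC[C@@H](CO)O1 | starting material
2 | 5‑bromopent‑1‑ene | C=CCCCBr | starting material
3 | sodium [(4R)‑2,2‑dimethyl‑1,3‑dioxolan‑4‑yl]methanolate | CC1(C)OC[C@@H](C[O-])O1.[Na+] | intermediate (not isolated)
4 | (4R)‑2,2‑dimethyl‑4‑[(pent‑4‑en‑1‑yloxy)methyl]‑1,3‑dioxolane | C=CCCCOC[C@@H]1COC(C)(C)O1 | intermediate
5 | (E)‑but‑2‑enal (crotonaldehyde) | C/C=C/C=O | starting material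
6 | (2E)‑6‑{[(4R)‑2,2‑dimethyl‑1,3‑dioxolan‑4‑yl]methoxy}hex‑2‑enal | O=C/C=C/CCCOC[C@@H]1COC(C)(C)O1 | intermediate
7 | pent‑1‑yne | CCCC#C | starting material
8 | chlorobis(cyclopentadienyl)[(1E)‑pent‑1‑en‑1‑yl]zirconium, Cp2Zr(Cl)(CH=CH‑nPr) | CCC/C=C/[Zr](Cl)(C1C=CC=C1)C1C=CC=C1 | intermediate (not isolated)
9 | (1E)‑1‑iodopent‑1‑ene | CCC/C=C/I | intermediate
10 | (trimethylsilyl)methylmagnesium chloride, Me3SiCH2MgCl | C[Si](C)(C)C[Mg]Cl | starting material
11 | [(2E)‑hex‑2‑en‑1‑yl](trimethyl)silane | CCC/C=C/C[Si](C)(C)C | intermediate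
12 | [(2E)‑1‑(trimethylsilyl)hex‑2‑en‑1‑yl]lithium, Li[CH(SiMe3)CH=CH‑nPr] | CCC/C=C/C([Li])[Si](C)(C)C | intermediate (not isolated)
13 | lithium tetraisopropoxy[(1E)‑1‑(trimethylsilyl)hex‑1‑en‑3‑yl]titanate, Li[Ti(OiPr)4(CH(nPr)CH=CHSiMe3)] (fluxional allyl, drawn with Ti on the propyl‑bearing carbon) | [Li+].CCCC(/C=C/[Si](C)(C)C)[Ti-](OC(C)C)(OC(C)C)(OC(C)C)OC(C)C | intermediate (not isolated)
14 | (4E,6R*,7S*,8E)‑1‑{[(4R)‑2,2‑dimethyl‑1,3‑dioxolan‑4‑yl]methoxy}‑7‑(trimethylsilyl)dodeca‑4,8‑dien‑6‑ol (anti; (6R,7S) drawn, the (6S,7R) partner is CCC/C=C/[C@@H]([Si](C)(C)C)[C@@H](O)/C=C/CCCOC[C@@H]1COC(C)(C)O1) | CCC/C=C/[C@H]([Si](C)(C)C)[C@H](O)/C=C/CCCOC[C@@H]1COC(C)(C)O1 | intermediate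
15 | (4R)‑4‑({[(4E,6E,8E)‑dodeca‑4,6,8‑trien‑1‑yl]oxy}methyl)‑2,2‑dimethyl‑1,3‑dioxolane | CCC/C=C/C=C/C=C/CCCOC[C@@H]1COC(C)(C)O1 | intermediate
16 | (2S)‑3‑{[(4E,6E,8E)‑dodeca‑4,6,8‑trien‑1‑yl]oxy}propane‑1,2‑diol | CCC/C=C/C=C/C=C/CCCOC[C@@H](O)CO | intermediate
17 | (2R)‑1‑{[tert‑butyl(dimethyl)silyl]oxy}‑3‑{[(4E,6E,8E)‑dodeca‑4,6,8‑trien‑1‑yl]oxy}propan‑2‑ol | CCC/C=C/C=C/C=C/CCCOC[C@@H](O)CO[Si](C)(C)C(C)(C)C | intermediate
18 | 4‑hydroxybenzoic acid | OC(=O)c1ccc(O)cc1 | starting material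
19 | tert‑butyl(dimethyl)silyl 4‑{[tert‑butyl(dimethyl)silyl]oxy}benzoate | CC(C)(C)[Si](C)(C)OC(=O)c1ccc(O[Si](C)(C)C(C)(C)C)cc1 | intermediate (not isolated)
20 | 4‑{[tert‑butyl(dimethyl)silyl]oxy}benzoic acid | CC(C)(C)[Si](C)(C)Oc1ccc(cc1)C(O)=O | intermediate
21 | (2R)‑1‑{[tert‑butyl(dimethyl)silyl]oxy}‑3‑{[(4E,6E,8E)‑dodeca‑4,6,8‑trien‑1‑yl]oxy}propan‑2‑yl 4‑{[tert‑butyl(dimethyl)silyl]oxy}benzoate | CCC/C=C/C=C/C=C/CCCOC[C@H](CO[Si](C)(C)C(C)(C)C)OC(=O)c1ccc(O[Si](C)(C)C(C)(C)C)cc1 | intermediate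
22 | (2S)‑1‑{[(4E,6E,8E)‑dodeca‑4,6,8‑trien‑1‑yl]oxy}‑3‑hydroxypropan‑2‑yl 4‑hydroxybenzoate | CCC/C=C/C=C/C=C/CCCOC[C@H](CO)OC(=O)c1ccc(O)cc1 | target

## Step count and risks

Total steps: 11. Longest linear sequence: 8 steps (1 → 2 → 5 → 6 → 7 → 8 → 10 → 11, from (R)‑solketal). Steps 3–4 and step 9 are side branches.

**Step 5 (most likely to fail).** Metallation of the γ‑alkyl allylsilane may be sluggish, and attack at the propyl‑bearing carbon or imperfect anti selectivity would erode yield and geometry. The fallback sets out from 1 and comes back at 15, replacing the allylation/elimination pair with a Julia–Kocienski olefination at C4=C5: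
- (R)‑solketal 1 is alkylated with excess 1,4‑dibromobutane (NaH, THF/DMF) to (4R)‑4‑[(4‑bromobutoxy)methyl]‑2,2‑dimethyl‑1,3‑dioxolane F1.
- Displacement with 1‑phenyl‑1H‑tetrazole‑5‑thiol (K2CO3, acetone) gives 5‑[(4‑{[(4R)‑2,2‑dimethyl‑1,3‑dioxolan‑4‑yl]methoxy}butyl)sulfanyl]‑1‑phenyl‑1H‑tetrazole F2.
- Oxidation ((NH4)6Mo7O24·4H2O cat., H2O2, EtOH) gives 5‑[(4‑{[(4R)‑2,2‑dimethyl‑1,3‑dioxolan‑4‑yl]methoxy}butyl)sulfonyl]‑1‑phenyl‑1H‑tetrazole F3.
- Deprotonation with KN(SiMe3)2 in DME at −60 °C and addition of commercial (2E,4E)‑octa‑2,4‑dienal gives 15 E‑selectively.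

**Step 6.** The allylic mesylate could be diverted to SN2′ chloride products, or material carrying some syn adduct would give 6Z triene. The fallback sets out from 14 and comes back at 15, using stereospecific syn elimination followed by thermodynamic control. KH in THF at 0 °C converts 14 cleanly into (4R)‑4‑({[(4E,6Z,8E)‑dodeca‑4,6,8‑trien‑1‑yl]oxy}methyl)‑2,2‑dimethyl‑1,3‑dioxolane F4. Catalytic I2 (2 mol %) in hexane under daylight at rt then equilibrates the central alkene to the all‑E triene 15, which is purified on AgNO3‑doped silica.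

**Step 11.** 2→3 migration of the aroyl group onto the freed primary hydroxyl during or after desilylation is the main danger; chromatography should be quick, cold and on H3BO3‑doped silica. The fallback sets out from 16 and comes back at 22, replacing silyl by levulinoyl protection:
- 16 is acylated selectively at the primary hydroxyl (levulinic anhydride, 2,4,6‑collidine, CH2Cl2, −40 °C) to (2R)‑3‑{[(4E,6E,8E)‑dodeca‑4,6,8‑trien‑1‑yl]oxy}‑2‑hydroxypropyl 4‑oxopentanoate F5.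
- 4‑Hydroxybenzoic acid 18 with levulinic anhydride/pyridine gives 4‑[(4‑oxopentanoyl)oxy]benzoic acid F6.
- DCC/DMAP coupling of F5 and F6 gives (2R)‑1‑{[(4E,6E,8E)‑dodeca‑4,6,8‑trien‑1‑yl]oxy}‑3‑[(4‑oxopentanoyl)oxy]propan‑2‑yl 4‑[(4‑oxopentanoyl)oxy]benzoate F7.
- N2H4·H2O in pyridine/AcOH (3:2) at 0 °C under argon removes both levulinates at about pH 5 and gives 22.

## Further compounds

F1 | step 5 | (4R)‑4‑[(4‑bromobutoxy)methyl]‑2,2‑dimethyl‑1,3‑dioxolane | BrCCCCOC[C@@H]1COC(C)(C)O1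
F2 | step 5 | 5‑[(4‑{[(4R)‑2,2‑dimethyl‑1,3‑dioxolan‑4‑yl]methoxy}butyl)sulfanyl]‑1‑phenyl‑1H‑tetrazole | CC1(C)OC[C@@H](COCCCCSc2nnnn2-c2ccccc2)O1
F3 | step 5 | 5‑[(4‑{[(4R)‑2,2‑dimethyl‑1,3‑dioxolan‑4‑yl]methoxy}butyl)sulfonyl]‑1‑phenyl‑1H‑tetrazole | CC1(C)OC[C@@H](COCCCCS(=O)(=O)c2nnnn2-c2ccccc2)O1
F4 | step 6 | (4R)‑4‑({[(4E,6Z,8E)‑dodeca‑4,6,8‑trien‑1‑yl]oxy}methyl)‑2,2‑dimethyl‑1,3‑dioxolane | CCC/C=C/C=C\C=C\CCCOC[C@@H]1COC(C)(C)O1
F5 | step 11 | (2R)‑3‑{[(4E,6E,8E)‑dodeca‑4,6,8‑trien‑1‑yl]oxy}‑2‑hydroxypropyl 4‑oxopentanoate | CCC/C=C/C=C/C=C/CCCOC[C@@H](O)COC(=O)CCC(C)=O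
F6 | step 11 | 4‑[(4‑oxopentanoyl)oxy]benzoic acid | CC(=O)CCC(=O)Oc1ccc(cc1)C(O)=O
F7 | step 11 | (2R)‑1‑{[(4E,6E,8E)‑dodeca‑4,6,8‑trien‑1‑yl]oxy}‑3‑[(4‑oxopentanoyl)oxy]propan‑2‑yl 4‑[(4‑oxopentanoyl)oxy]benzoate | CCC/C=C/C=C/C=C/CCCOC[C@H](COC(=O)CCC(C)=O)OC(=O)c1ccc(OC(=O)CCC(C)=O)cc1
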